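The 2,3-dihydro-1,4-benzodioxine ring is cut at the aryl C8a–O1 bond and at C2–C3. Both bonds form in one operation from an acyclic mixed acetal of 3,4-bis(benzyloxy)benzaldehyde, whose two oxygens carry an o-iodoaryl triflate (ring A) and a CH2CO2Me group: the aryne generated next to the aryloxy oxygen is captured by the glycolate oxygen, and the resulting 1,3-benzodioxolium ylide undergoes a [1,2]-shift that expands the ring to the dioxane. The step exploits C3, a benzylic carbon flanked by O4 and the catechol ring (latent oxocarbenium ion), and C2, an ester-stabilised ylide carbon on O1. Dehydrogenation and carboxy-directed asymmetric hydrogenation set the cis (2R,3R) centres; a Horner–Wadsworth–Emmons union with an (R)-lactate phosphonate and debenzylation finish.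

Key step: step 6

Assumption: compounds 8 to 13 are racemic or achiral and are written without stereodescriptors; the ligand configuration in step 9 is the one that gives the (2R,3R) acid, the sense being checked in a first run.

Step 1
Reactants: 1 2,4-dihydroxybenzaldehyde
Product: 2 2,4-dihydroxy-3-iodobenzaldehyde
Conditions: I2, HIO3, EtOH/H2O, 25 °C
Reagents that add atoms: iodine, [I][I]; iodic acid, O[I](=O)=O
Why: Electrophilic aromatic iodination should go to C3, the position ortho to both hydroxyl groups, as in the iodination of resorcinols between the two hydroxyls.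

Step 2
Reactants: 2 2,4-dihydroxy-3-iodobenzaldehyde; 3 3,4-bis(benzyloxy)benzyl chloride
Product: 4 4-{[3,4-bis(benzyloxy)phenyl]methoxy}-2-hydroxy-3-iodobenzaldehyde
Conditions: K2CO3 (1.05 equiv), KI (cat.), DMF, 25 °C
Reagents that add atoms: none
Why: Williamson ether synthesis; the 4-OH para to the formyl group is the more acidic and the 2-OH is hydrogen-bonded to the aldehyde, so monoalkylation at O4 is expected.

Step 3
Reactants: 4 4-{[3,4-bis(benzyloxy)phenyl]methoxy}-2-hydroxy-3-iodobenzaldehyde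
Product: 5 3-{[3,4-bis(benzyloxy)phenyl]methoxy}-6-formyl-2-iodophenyl trifluoromethanesulfonate
Conditions: Tf2O, pyridine, CH2Cl2, 0 °C
Reagents that add atoms: trifluoromethanesulfonic anhydride, O=S(=O)(OS(=O)(=O)C(F)(F)F)C(F)(F)F
Why: O-sulfonylation of the remaining phenol places the leaving group for aryne formation next to the iodide.

Step 4
Reactants: 5 3-{[3,4-bis(benzyloxy)phenyl]methoxy}-6-formyl-2-iodophenyl trifluoromethanesulfonate
Product: 6 3-{[3,4-bis(benzyloxy)phenyl]methoxy}-6-(dimethoxymethyl)-2-iodophenyl trifluoromethanesulfonate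
Conditions: HC(OMe)3, MeOH, p-TsOH (cat.), 25 °C; Et3N quench
Reagents that add atoms: trimethyl orthoformate, COC(OC)OC; methanol, CO
Why: Acid-catalysed acetalisation masks the electron-poor aldehyde against the Grignard reagent of step 6, while the aryl triflate, iodide and ethers are inert.

Step 5
Reactants: 6 3-{[3,4-bis(benzyloxy)phenyl]methoxy}-6-(dimethoxymethyl)-2-iodophenyl trifluoromethanesulfonate; 7 methyl glycolate
Product: 8 methyl 2-{[3,4-bis(benzyloxy)phenyl][4-(dimethoxymethyl)-2-iodo-3-(trifluoromethanesulfonyloxy)phenoxy]methoxy}acetate (racemic)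
Conditions: DDQ (1.2 equiv), 7 (5 equiv), 2,6-di-tert-butylpyridine, 4 Å molecular sieves, CH2Cl2, 0 °C
Reagents that add atoms: none
Why: DDQ-mediated oxidative C–H etherification (cross-dehydrogenative coupling): hydride abstraction from the 3,4-dialkoxybenzylic ether CH2 gives an oxocarbenium ion that methyl glycolate should trap, while the unsubstituted benzyl ethers are far less electron-rich.

Step 6
Reactants: 8 methyl 2-{[3,4-bis(benzyloxy)phenyl][4-(dimethoxymethyl)-2-iodo-3-(trifluoromethanesulfonyloxy)phenoxy]methoxy}acetate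
Product: 11 methyl 3-[3,4-bis(benzyloxy)phenyl]-7-(dimethoxymethyl)-2,3-dihydro-1,4-benzodioxine-2-carboxylate (racemic cis/trans mixture), via aryne 9 (not isolated), via benzodioxolium ylide 10 (not isolated)
Conditions: Me3SiCH2MgCl (1.2 equiv), THF, −78 °C to 25 °C
Reagents that add atoms: none
Why: Proposed new method: Iodine–magnesium exchange at the C–I bond and loss of Mg(Cl)OTf give aryne 9, whose carbon ortho to the aryloxy oxygen is attacked by the glycolate oxygen of the acetal (5-exo-dig, forming the aryl C–O bond and a 1,3-benzodioxolium ring), and the aryl anion so formed removes a proton from the OCH2CO2Me group to give the ester-stabilised oxonium ylide 10. The benzylic acetal carbon then shifts from O+ to the ylide carbon ([1,2]-Stevens shift, in its stepwise limit a 6-(enolexo)-endo-trig recombination of an aryloxyacetate enolate with the tethered aryl oxocarbenium ion), which forms the C2–C3 bond and expands the five-membered ring to the 1,4-dioxane. The closest known reaction types are the aryne-triggered ammonium and sulfonium ylide formation/Stevens rearrangements of tertiary amines and sulfides and the carbenoid-mediated oxonium-ylide ring expansion of 2-aryl-1,3-dioxolanes to 1,4-dioxanes; new is the entry to an oxonium ylide by O-arylation of an acetal oxygen. C2 and C3 are created without control, which is accepted because both centres are erased in step 7 and set in step 9. The selectivity needed is O-capture at the aryne carbon next to the aryloxy group and a [1,2]- rather than a [2,3]-shift: the two-atom tether allows only the five-membered closure, Me3SiCH2MgCl is too poor a nucleophile to add to the aryne or the ester at −78 °C, and the oxygen- and aryl-stabilised migrating carbon favours the [1,2]-path.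

Step 7
Reactants: 11 methyl 3-[3,4-bis(benzyloxy)phenyl]-7-(dimethoxymethyl)-2,3-dihydro-1,4-benzodioxine-2-carboxylate
Product: 12 methyl 3-[3,4-bis(benzyloxy)phenyl]-7-(dimethoxymethyl)-1,4-benzodioxine-2-carboxylate
Conditions: DDQ (2 equiv), 1,4-dioxane, 80 °C
Reagents that add atoms: none
Why: DDQ dehydrogenation as in the conversion of flavanones and chromans to flavones and chromenes: hydride abstraction from the doubly activated benzylic C3–H and loss of the acidic C2–H should give the conjugated enol ether from either diastereomer.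

Step 8
Reactants: 12 methyl 3-[3,4-bis(benzyloxy)phenyl]-7-(dimethoxymethyl)-1,4-benzodioxine-2-carboxylate
Product: 13 3-[3,4-bis(benzyloxy)phenyl]-7-(dimethoxymethyl)-1,4-benzodioxine-2-carboxylic acid
Conditions: LiOH·H2O, THF/H2O, 0 to 25 °C; then 1 M HCl to pH 5 at 0 °C
Reagents that add atoms: lithium hydroxide, [Li+].[OH-]
Why: Saponification of the methyl ester gives the carboxylic acid that directs the hydrogenation of step 9, and the mild acidification spares the dimethyl acetal.

Step 9
Reactants: 13 3-[3,4-bis(benzyloxy)phenyl]-7-(dimethoxymethyl)-1,4-benzodioxine-2-carboxylic acid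
Product: 15 (2R,3R)-3-[3,4-bis(benzyloxy)phenyl]-7-formyl-2,3-dihydro-1,4-benzodioxine-2-carboxylic acid, via acetal acid 14 (not isolated)
Conditions: [Ir(cod)(SIPHOX)][B(3,5-(CF3)2C6H3)4] (2 mol%; ligand of like axial and central configuration, in the enantiomer that leads to the 2R,3R acid), H2 (10 atm), Et3N (0.5 equiv), MeOH, 45 °C; then 1 M HCl, THF/H2O, 25 °C
Reagents that add atoms: water, O
Why: Carboxy-directed iridium-catalysed asymmetric hydrogenation of an α-aryloxy α,β-unsaturated acid: syn addition of H2 to C2=C3 makes carboxyl and aryl cis, the chiral spiro phosphine–oxazoline ligand selects the face that gives (2R,3R), and the dilute acid work-up hydrolyses the acetal.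

Step 10
Reactants: 16 1-(benzyloxy)-4-bromo-2-methoxybenzene; 17 tert-butyl (2R)-oxirane-2-carboxylate
Product: 19 tert-butyl (2R)-3-[4-(benzyloxy)-3-methoxyphenyl]-2-hydroxypropanoate, via arylmagnesium bromide 18 (not isolated)
Conditions: Mg, THF, 40 °C; then CuI (10 mol%), 17, THF, −40 to 0 °C
Reagents that add atoms: none
Why: Copper-catalysed ring opening of the glycidate at its terminal carbon by the aryl Grignard reagent leaves the stereocentre untouched, so the (R)-epoxide gives the (R)-hydroxy ester.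

Step 11
Reactants: 19 tert-butyl (2R)-3-[4-(benzyloxy)-3-methoxyphenyl]-2-hydroxypropanoate; 20 2-(diethoxyphosphoryl)acetic acid
Product: 21 tert-butyl (2R)-3-[4-(benzyloxy)-3-methoxyphenyl]-2-{[2-(diethoxyphosphoryl)acetyl]oxy}propanoate
Conditions: DCC, DMAP (cat.), CH2Cl2, 0 to 25 °C
Reagents that add atoms: none
Why: Steglich esterification of the secondary alcohol proceeds at oxygen without touching the stereocentre.

Step 12
Reactants: 15 (2R,3R)-3-[3,4-bis(benzyloxy)phenyl]-7-formyl-2,3-dihydro-1,4-benzodioxine-2-carboxylic acid; 21 tert-butyl (2R)-3-[4-(benzyloxy)-3-methoxyphenyl]-2-{[2-(diethoxyphosphoryl)acetyl]oxy}propanoate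
Product: 22 (2R,3R)-3-[3,4-bis(benzyloxy)phenyl]-7-[(1E)-3-{[(2R)-3-[4-(benzyloxy)-3-methoxyphenyl]-1-tert-butoxy-1-oxopropan-2-yl]oxy}-3-oxoprop-1-en-1-yl]-2,3-dihydro-1,4-benzodioxine-2-carboxylic acid
Conditions: LiCl, iPr2NEt (3 equiv), MeCN, 25 °C
Reagents that add atoms: none
Why: Horner–Wadsworth–Emmons olefination under Masamune–Roush conditions should give the (E)-cinnamate, and the weak amine base leaves C2 (present as carboxylate) and the lactate centre untouched.

Step 13
Reactants: 22 (2R,3R)-3-[3,4-bis(benzyloxy)phenyl]-7-[(1E)-3-{[(2R)-3-[4-(benzyloxy)-3-methoxyphenyl]-1-tert-butoxy-1-oxopropan-2-yl]oxy}-3-oxoprop-1-en-1-yl]-2,3-dihydro-1,4-benzodioxine-2-carboxylic acid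
Product: 23 target
Conditions: BCl3 (1 M in CH2Cl2), pentamethylbenzene, CH2Cl2, −78 to −20 °C; then MeOH
Reagents that add atoms: none
Why: Lewis-acid debenzylation with a non-basic cation scavenger should cleave the three aryl benzyl ethers and the tert-butyl ester at low temperature without reducing the alkene, cleaving the aryl methyl ether or epimerising the cis acid.

Compound list
1 | 2,4-dihydroxybenzaldehyde | O=Cc1ccc(O)cc1O | starting material
2 | 2,4-dihydroxy-3-iodobenzaldehyde | O=Cc1ccc(O)c(I)c1O | intermediate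
3 | 3,4-bis(benzyloxy)benzyl chloride | ClCc1ccc(OCc2ccccc2)c(OCc2ccccc2)c1 | starting material
4 | 4-{[3,4-bis(benzyloxy)phenyl]methoxy}-2-hydroxy-3-iodobenzaldehyde | O=Cc1ccc(OCc2ccc(OCc3ccccc3)c(OCc3ccccc3)c2)c(I)c1O | intermediate
5 | 3-{[3,4-bis(benzyloxy)phenyl]methoxy}-6-formyl-2-iodophenyl trifluoromethanesulfonate | O=Cc1ccc(OCc2ccc(OCc3ccccc3)c(OCc3ccccc3)c2)c(I)c1OS(=O)(=O)C(F)(F)F | intermediate
6 | 3-{[3,4-bis(benzyloxy)phenyl]methoxy}-6-(dimethoxymethyl)-2-iodophenyl trifluoromethanesulfonate | COC(OC)c1ccc(OCc2ccc(OCc3ccccc3)c(OCc3ccccc3)c2)c(I)c1OS(=O)(=O)C(F)(F)F | intermediate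
7 | methyl glycolate | COC(=O)CO | starting material
8 | methyl 2-{[3,4-bis(benzyloxy)phenyl][4-(dimethoxymethyl)-2-iodo-3-(trifluoromethanesulfonyloxy)phenoxy]methoxy}acetate (racemic) | COC(=O)COC(Oc1ccc(C(OC)OC)c(OS(=O)(=O)C(F)(F)F)c1I)c1ccc(OCc2ccccc2)c(OCc2ccccc2)c1 | intermediate
9 | methyl 2-{[3,4-bis(benzyloxy)phenyl][4-(dimethoxymethyl)-2,3-didehydrophenoxy]methoxy}acetate (aryne) | COC(=O)COC(OC1=CC=C(C(OC)OC)C#C1)c1ccc(OCc2ccccc2)c(OCc2ccccc2)c1 | intermediate
10 | 2-[3,4-bis(benzyloxy)phenyl]-5-(dimethoxymethyl)-1,3-benzodioxol-3-ium-3-yl(methoxycarbonyl)methanide (oxonium ylide) | COC(=O)[CH-][O+]1c2cc(C(OC)OC)ccc2OC1c1ccc(OCc2ccccc2)c(OCc2ccccc2)c1 | intermediate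
11 | methyl 3-[3,4-bis(benzyloxy)phenyl]-7-(dimethoxymethyl)-2,3-dihydro-1,4-benzodioxine-2-carboxylate (racemic cis/trans mixture) | COC(=O)C1Oc2cc(C(OC)OC)ccc2OC1c1ccc(OCc2ccccc2)c(OCc2ccccc2)c1 | intermediate
12 | methyl 3-[3,4-bis(benzyloxy)phenyl]-7-(dimethoxymethyl)-1,4-benzodioxine-2-carboxylate | COC(=O)C1=C(c2ccc(OCc3ccccc3)c(OCc3ccccc3)c2)Oc2ccc(C(OC)OC)cc2O1 | intermediate
13 | 3-[3,4-bis(benzyloxy)phenyl]-7-(dimethoxymethyl)-1,4-benzodioxine-2-carboxylic acid | OC(=O)C1=C(c2ccc(OCc3ccccc3)c(OCc3ccccc3)c2)Oc2ccc(C(OC)OC)cc2O1 | intermediate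
14 | (2R,3R)-3-[3,4-bis(benzyloxy)phenyl]-7-(dimethoxymethyl)-2,3-dihydro-1,4-benzodioxine-2-carboxylic acid | COC(OC)c1ccc2c(c1)O[C@@H](C(=O)O)[C@@H](c1ccc(OCc3ccccc3)c(OCc3ccccc3)c1)O2 | intermediate
15 | (2R,3R)-3-[3,4-bis(benzyloxy)phenyl]-7-formyl-2,3-dihydro-1,4-benzodioxine-2-carboxylic acid | O=Cc1ccc2c(c1)O[C@@H](C(=O)O)[C@@H](c1ccc(OCc3ccccc3)c(OCc3ccccc3)c1)O2 | intermediate
16 | 1-(benzyloxy)-4-bromo-2-methoxybenzene | COc1cc(Br)ccc1OCc1ccccc1 | starting material
17 | tert-butyl (2R)-oxirane-2-carboxylate | CC(C)(C)OC(=O)[C@H]1CO1 | starting material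
18 | [4-(benzyloxy)-3-methoxyphenyl]magnesium bromide | COc1cc([Mg]Br)ccc1OCc1ccccc1 | intermediate
19 | tert-butyl (2R)-3-[4-(benzyloxy)-3-methoxyphenyl]-2-hydroxypropanoate | COc1cc(C[C@@H](O)C(=O)OC(C)(C)C)ccc1OCc1ccccc1 | intermediate
20 | 2-(diethoxyphosphoryl)acetic acid | CCOP(=O)(CC(=O)O)OCC | starting material
21 | tert-butyl (2R)-3-[4-(benzyloxy)-3-methoxyphenyl]-2-{[2-(diethoxyphosphoryl)acetyl]oxy}propanoate | COc1cc(C[C@@H](OC(=O)CP(=O)(OCC)OCC)C(=O)OC(C)(C)C)ccc1OCc1ccccc1 | intermediate
22 | (2R,3R)-3-[3,4-bis(benzyloxy)phenyl]-7-[(1E)-3-{[(2R)-3-[4-(benzyloxy)-3-methoxyphenyl]-1-tert-butoxy-1-oxopropan-2-yl]oxy}-3-oxoprop-1-en-1-yl]-2,3-dihydro-1,4-benzodioxine-2-carboxylic acid | COc1cc(C[C@@H](OC(=O)/C=C/c2ccc3c(c2)O[C@@H](C(=O)O)[C@@H](c2ccc(OCc4ccccc4)c(OCc4ccccc4)c2)O3)C(=O)OC(C)(C)C)ccc1OCc1ccccc1 | intermediate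
23 | (2R,3R)-7-[(1E)-3-{[(1R)-1-carboxy-2-(4-hydroxy-3-methoxyphenyl)ethyl]oxy}-3-oxoprop-1-en-1-yl]-3-(3,4-dihydroxyphenyl)-2,3-dihydro-1,4-benzodioxine-2-carboxylic acid | COc1cc(C[C@@H](OC(=O)/C=C/c2ccc3c(c2)O[C@@H](C(=O)O)[C@@H](c2ccc(O)c(O)c2)O3)C(=O)O)ccc1O | target

Total step count: 13. Longest linear sequence: 11 steps (steps 1 to 9, 12 and 13).

Steps most likely to fail

Step 6 (Proposed new method). The aryne may be diverted before the acetal oxygen captures it (addition of the organomagnesium reagent, ene reaction with a benzylic C–H), or the ylide may fragment to aldehyde and aryloxyacetate instead of undergoing the shift. The fallback uses known chemistry, sets out from 3 and returns at 11. Commercial 3,4-dihydroxybenzaldehyde is alkylated at O4 with 3 (K2CO3, DMF) to 4-{[3,4-bis(benzyloxy)phenyl]methoxy}-3-hydroxybenzaldehyde F1. The remaining phenol is alkylated with methyl bromoacetate to methyl 2-(2-{[3,4-bis(benzyloxy)phenyl]methoxy}-5-formylphenoxy)acetate F2, and the aldehyde is masked as the dimethyl acetal F3 (HC(OMe)3, MeOH, acid catalyst). LiN(SiMe3)2 and Me3SiCl give the silyl ketene acetal F4. DDQ (2,6-dichloropyridine, LiClO4, CH2Cl2) then abstracts hydride from the dialkoxybenzylic ether, and the tethered enol silane closes the ring in an oxidative Mukaiyama-type cyclisation to 11. In this fallback the ring closure forms only the C2–C3 bond.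

Step 5. Hydride abstraction may be slow because the ether oxygen carries an electron-poor aryl group, the acetal C–H may be oxidised further, or the acid-labile mixed acetal may be lost on work-up. The fallback builds the acetal by alkylation instead of oxidation, sets out from 2 and returns at 8. Compound 2 is silylated at O4 (t-BuMe2SiCl, imidazole) to 4-[(tert-butyldimethylsilyl)oxy]-2-hydroxy-3-iodobenzaldehyde F5 and triflated to 3-[(tert-butyldimethylsilyl)oxy]-6-formyl-2-iodophenyl trifluoromethanesulfonate F6. Acetalisation as in step 4 gives the silyl ether dimethyl acetal F7, and Bu4NF/AcOH frees the phenol, 6-(dimethoxymethyl)-3-hydroxy-2-iodophenyl trifluoromethanesulfonate F8. Separately, commercial 3,4-bis(benzyloxy)benzaldehyde and 7 (p-TsOH, benzene, removal of water) give the bis(glycolate) acetal F9, which acetyl chloride (ZnCl2 cat.) converts to the α-chloro ether methyl 2-{[3,4-bis(benzyloxy)phenyl](chloro)methoxy}acetate F10. O-Alkylation of F8 with F10 (iPr2NEt, CH2Cl2, 0 °C) gives 8.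

Step 9. Turnover may be poor at the hindered tetrasubstituted enol ether double bond, or facial discrimination may be low. The fallback separates reduction from enantioselection, sets out from 12 and returns at 14. Ester 12 is hydrogenated with the achiral complex [Ir(cod)(PCy3)(py)]PF6 (H2, CH2Cl2) to the racemic cis ester, methyl rac-(2R,3R)-3-[3,4-bis(benzyloxy)phenyl]-7-(dimethoxymethyl)-2,3-dihydro-1,4-benzodioxine-2-carboxylate F11 (syn addition). A lipase (hydrolase class, enzyme chosen by screening, phosphate buffer/MTBE) then hydrolyses only the (2R,3R) enantiomer, a kinetic resolution known for 1,4-benzodioxane-2-carboxylates, to acid 14, which the acid work-up of step 9 converts to 15.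

Further compounds
F1 | step 6 | 4-{[3,4-bis(benzyloxy)phenyl]methoxy}-3-hydroxybenzaldehyde | O=Cc1ccc(OCc2ccc(OCc3ccccc3)c(OCc3ccccc3)c2)c(O)c1
F2 | step 6 | methyl 2-(2-{[3,4-bis(benzyloxy)phenyl]methoxy}-5-formylphenoxy)acetate | COC(=O)COc1cc(C=O)ccc1OCc1ccc(OCc2ccccc2)c(OCc2ccccc2)c1
F3 | step 6 | methyl 2-[2-{[3,4-bis(benzyloxy)phenyl]methoxy}-5-(dimethoxymethyl)phenoxy]acetate | COC(=O)COc1cc(C(OC)OC)ccc1OCc1ccc(OCc2ccccc2)c(OCc2ccccc2)c1
F4 | step 6 | {2-[2-{[3,4-bis(benzyloxy)phenyl]methoxy}-5-(dimethoxymethyl)phenoxy]-1-methoxyethenyl}oxy(trimethyl)silane | COC(O[Si](C)(C)C)=COc1cc(C(OC)OC)ccc1OCc1ccc(OCc2ccccc2)c(OCc2ccccc2)c1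
F5 | step 5 | 4-[(tert-butyldimethylsilyl)oxy]-2-hydroxy-3-iodobenzaldehyde | CC(C)(C)[Si](C)(C)Oc1ccc(C=O)c(O)c1I
F6 | step 5 | 3-[(tert-butyldimethylsilyl)oxy]-6-formyl-2-iodophenyl trifluoromethanesulfonate | CC(C)(C)[Si](C)(C)Oc1ccc(C=O)c(OS(=O)(=O)C(F)(F)F)c1I
F7 | step 5 | 3-[(tert-butyldimethylsilyl)oxy]-6-(dimethoxymethyl)-2-iodophenyl trifluoromethanesulfonate | COC(OC)c1ccc(O[Si](C)(C)C(C)(C)C)c(I)c1OS(=O)(=O)C(F)(F)F
F8 | step 5 | 6-(dimethoxymethyl)-3-hydroxy-2-iodophenyl trifluoromethanesulfonate | COC(OC)c1ccc(O)c(I)c1OS(=O)(=O)C(F)(F)F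
F9 | step 5 | dimethyl 2,2'-{[3,4-bis(benzyloxy)phenyl]methylenebis(oxy)}diacetate | COC(=O)COC(OCC(=O)OC)c1ccc(OCc2ccccc2)c(OCc2ccccc2)c1
F10 | step 5 | methyl 2-{[3,4-bis(benzyloxy)phenyl](chloro)methoxy}acetate (racemic) | COC(=O)COC(Cl)c1ccc(OCc2ccccc2)c(OCc2ccccc2)c1
F11 | step 9 | methyl rac-(2R,3R)-3-[3,4-bis(benzyloxy)phenyl]-7-(dimethoxymethyl)-2,3-dihydro-1,4-benzodioxine-2-carboxylate (racemic cis) | COC(OC)c1ccc2c(c1)O[C@@H](C(=O)OC)[C@@H](c1ccc(OCc3ccccc3)c(OCc3ccccc3)c1)O2
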